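The cycloheptene ring (C3a, C4, C5, C6, C7, C8, C8a; azulene numbering) shares only the C3a–C8a bond with the cyclopentane, and its C6=C7 alkene and oxygenated C4 sit where a vinylcarbenoid/1-siloxydiene [4+3] annulation places them. The ring is therefore cut into C5–C6–C7 and C8–C8a–C3a–C4. One rhodium-carbenoid cyclopropanation/divinylcyclopropane rearrangement forms C7–C8 and C4–C5 together. Its precursor is a cyclopentane bearing adjacent exocyclic methylene (C8) and silyl enol ether (C4) groups, made by ozonolysis/aldol remodelling of (S)-terpinen-4-ol, whose carbinol carbon becomes C3. The resulting C3a=C8a alkene later accepts the angular methyl group; a sulfone on C7 is removed reductively.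

Key step: step 6

Remark: ring positions of all bicyclic compounds are given in the azulene numbering of the target (C1 to C8a).
Assumption: the C4 carbinol centre created in step 6 is not controlled and is erased in step 8, so 10 to 13 are drawn without a descriptor at that centre (and at the two new cyclopropane carbons of 10); both epimers are carried forward together.
Assumption: (S)-(+)-terpinen-4-ol is bought as the single enantiomer.

Step 1
Reactants: 1 (S)-terpinen-4-ol
Product: 2 triethyl{[(1S)-4-methyl-1-(propan-2-yl)cyclohex-3-en-1-yl]oxy}silane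
Conditions: Et3SiOSO2CF3, 2,6-lutidine, CH2Cl2, 0 °C to rt
Reagents that add atoms: triethylsilyl trifluoromethanesulfonate, CC[Si](CC)(CC)OS(=O)(=O)C(F)(F)F
Why: Silyl triflate silylation of the hindered tertiary alcohol (no stereocentre is touched); the silyl ether keeps this oxygen from acting as a β-leaving group in the aldol condensation of step 2.

Step 2
Reactants: 2 triethyl{[(1S)-4-methyl-1-(propan-2-yl)cyclohex-3-en-1-yl]oxy}silane
Product: 4 (5R)-2-methyl-5-(propan-2-yl)-5-[(triethylsilyl)oxy]cyclopent-1-ene-1-carbaldehyde, via keto aldehyde 3 (not isolated)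
Conditions: O3, CH2Cl2, −78 °C; Me2S, −78 °C to rt; then piperidine, AcOH, toluene, 60 °C
Reagents that add atoms: ozone, [O-][O+]=O
Why: Ozonolysis cleaves the ring alkene to keto aldehyde 3, and the piperidinium acetate-mediated intramolecular aldol condensation (aldehyde enamine onto the methyl ketone, five-membered ring closure, dehydration of the new tertiary aldol hydroxyl rather than loss of the silyloxy group) recloses the skeleton as a cyclopentene enal; the carbinol centre is not involved.

Step 3
Reactants: 4 (5R)-2-methyl-5-(propan-2-yl)-5-[(triethylsilyl)oxy]cyclopent-1-ene-1-carbaldehyde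
Product: 5 triethyl{[(E)-{(2R)-5-methylidene-2-(propan-2-yl)-2-[(triethylsilyl)oxy]cyclopentylidene}methyl]oxy}silane
Conditions: KN(SiMe3)2, THF, −78 °C; Et3SiCl, −78 to 0 °C
Reagents that add atoms: chlorotriethylsilane, CC[Si](Cl)(CC)CC
Why: Kinetic γ-deprotonation of the enal at the methyl group syn to the formyl group (the ring methylene is anti) and O-silylation of the potassium dienolate should give the s-cis-locked silyl dienol ether; its enol ether geometry (E expected from the s-cis enal conformer) leaves no lasting stereocentre.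

Step 4
Reactants: 6 sodium benzenesulfinate; 7 3-chloro-2-methylprop-1-ene
Product: 8 [(2-methylprop-2-en-1-yl)sulfonyl]benzene
Conditions: NaI (cat.), DMF, 60 °C
Reagents that add atoms: none
Why: SN2 S-alkylation of the sulfinate by the allylic chloride.

Step 5
Reactants: 8 [(2-methylprop-2-en-1-yl)sulfonyl]benzene
Product: 9 [(1-diazo-2-methylprop-2-en-1-yl)sulfonyl]benzene
Conditions: 4-acetamidobenzenesulfonyl azide, DBU, MeCN, 0 °C; used at once
Reagents that add atoms: 4-acetamidobenzenesulfonyl azide, CC(=O)Nc1ccc(cc1)S(=O)(=O)N=[N+]=[N-]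
Why: Regitz diazo transfer to the sulfonyl- and vinyl-activated methylene; the product is kept cold and used immediately because vinyldiazo compounds cyclize to pyrazoles.

Step 6
Reactants: 5 triethyl{[(E)-{(2R)-5-methylidene-2-(propan-2-yl)-2-[(triethylsilyl)oxy]cyclopentylidene}methyl]oxy}silane; 9 [(1-diazo-2-methylprop-2-en-1-yl)sulfonyl]benzene
Product: 12 (3R)-6-methyl-7-(phenylsulfonyl)-3-(propan-2-yl)-1,2,3,4,5,8-hexahydroazulene-3,4-diol, via spirocyclic divinylcyclopropane 10 (not isolated), via bis-silyl cycloadduct 11 (not isolated)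
Conditions: Rh2(O2CC7H15)4 (1 mol %), toluene, −20 °C to rt, slow addition of 9; then 80 °C; then HF·pyridine, pyridine, THF, 0 °C to rt
Reagents that add atoms: none
Why: The dirhodium carbenoid formed from 9 by loss of N2 is attacked at its carbene carbon by the unsubstituted methylene terminus of 5 to give spirocyclopropane 10 (new C7–C8 bond), whose isopropenyl and siloxyvinyl arms then undergo a [3,3]-sigmatropic (Cope) rearrangement that forms C4–C5 and cleaves the transient cyclopropane bond. The closest known reaction type is the tandem cyclopropanation/divinylcyclopropane rearrangement ([4+3] annulation) of donor/acceptor vinylcarbenoids with 1-siloxy-1,3-dienes. The seven-membered ring closes in the sigmatropic step through a boat-like transition state with the diene held s-cis by the cyclopentane; a trans-divinyl isomer of 10 can reach the same product on warming because its donor (dienol ether) and acceptor (sulfone) substituents allow reversible opening of the cyclopropane. The only new stereocentre, the silyloxy-bearing C4, is not controlled and need not be, since step 8 oxidizes it, while the C3 carbinol centre is untouched. The step needs chemoselectivity for the 1,1-disubstituted methylene over the trisubstituted enol ether (secured by sterics and the large HOMO coefficient at the dienol ether terminus) and attack at the carbene carbon rather than at the vinylogous position (secured by the non-polar solvent and the carboxylate catalyst); the C6=C7 position of the new alkene follows from the mechanism. Buffered fluoride then removes both silyl groups without a base that could shift the vinyl sulfone.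

Step 7
Reactants: 12 (3R)-6-methyl-7-(phenylsulfonyl)-3-(propan-2-yl)-1,2,3,4,5,8-hexahydroazulene-3,4-diol
Product: 13 (3R)-6-methyl-3-(propan-2-yl)-1,2,3,4,5,8-hexahydroazulene-3,4-diol
Conditions: Na(Hg) (6 % Na), Na2HPO4, MeOH/THF, −20 to 0 °C
Reagents that add atoms: none
Why: Reductive desulfonylation of the vinyl sulfone by electron transfer (vinyl radical/anion protonated by methanol) should replace the sulfonyl group by hydrogen without moving the ring alkene, the phosphate buffer suppressing base-induced vinyl-to-allyl sulfone isomerization.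

Step 8
Reactants: 13 (3R)-6-methyl-3-(propan-2-yl)-1,2,3,4,5,8-hexahydroazulene-3,4-diol
Product: 14 (3R)-3-hydroxy-6-methyl-3-(propan-2-yl)-2,3,5,8-tetrahydroazulen-4(1H)-one
Conditions: MnO2, CH2Cl2, rt
Reagents that add atoms: none
Why: Chemoselective MnO2 oxidation of the secondary allylic alcohol (the tertiary allylic alcohol cannot be oxidized) should convert both C4 epimers into one enone under neutral conditions that leave the β,γ-alkene in place.

Step 9
Reactants: 14 (3R)-3-hydroxy-6-methyl-3-(propan-2-yl)-2,3,5,8-tetrahydroazulen-4(1H)-one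
Product: 16 (3R,3aR,8aR)-3-hydroxy-6,8a-dimethyl-3-(propan-2-yl)-2,3,3a,5,8,8a-hexahydroazulen-4(1H)-one, via dilithium enolate alkoxide 15 (not isolated)
Conditions: Me2CuLi (4 equiv, from CuI and MeLi), Et2O, −40 to 0 °C; then AcOH, −78 °C
Reagents that add atoms: lithium dimethylcuprate, [Li+].C[Cu-]C
Why: Conjugate (1,4-) addition of the Gilman cuprate to the s-trans enone should place the methyl group on C8a from the face of the C3 alkoxide, anti to the bulky isopropyl group, and protonation of enolate 15 sets C3a, where the trans-fused ketone (C4 anti to the isopropyl group and hydrogen-bonded to the C3 hydroxyl) is expected to be the more stable epimer and reachable by mild enolization if the cis isomer forms first.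

Step 10
Reactants: 16 (3R,3aR,8aR)-3-hydroxy-6,8a-dimethyl-3-(propan-2-yl)-2,3,3a,5,8,8a-hexahydroazulen-4(1H)-one
Product: 17 (3R,3aS,4S,8aR)-6,8a-dimethyl-3-(propan-2-yl)-1,2,3,3a,4,5,8,8a-octahydroazulene-3,4-diol
Conditions: Me4NBH(OAc)3, MeCN/AcOH, −30 °C
Reagents that add atoms: none
Why: In this hydroxyl-directed Evans–Saksena reduction the C3 hydroxyl should exchange onto boron and deliver hydride through a chair-like six-membered transition state to the ketone face that carries the angular methyl group, giving the equatorial 4S alcohol (1,3-anti diol) that an external hydride from the open face would not give.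

Step 11
Reactants: 17 (3R,3aS,4S,8aR)-6,8a-dimethyl-3-(propan-2-yl)-1,2,3,3a,4,5,8,8a-octahydroazulene-3,4-diol; 18 2-acetoxybenzoyl chloride
Product: 20 (3R,3aS,4S,8aR)-3-hydroxy-6,8a-dimethyl-3-(propan-2-yl)-1,2,3,3a,4,5,8,8a-octahydroazulen-4-yl 2-hydroxybenzoate, via acetylsalicylate ester 19 (not isolated)
Conditions: pyridine, DMAP, CH2Cl2, 0 °C to rt; then pyrrolidine, rt
Reagents that add atoms: none
Why: DMAP-catalysed acylation of the secondary alcohol (the hindered tertiary alcohol does not react) is followed in the same flask by chemoselective aminolysis of the phenolic acetate, the hindered alkyl salicylate being left intact and no stereocentre being touched.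

Compound list
1 | (S)-(+)-terpinen-4-ol, (1S)-4-methyl-1-(propan-2-yl)cyclohex-3-en-1-ol | CC1=CC[C@](O)(C(C)C)CC1 | starting material
2 | triethyl{[(1S)-4-methyl-1-(propan-2-yl)cyclohex-3-en-1-yl]oxy}silane | CC1=CC[C@](O[Si](CC)(CC)CC)(C(C)C)CC1 | intermediate
3 | (3S)-6-oxo-3-(propan-2-yl)-3-[(triethylsilyl)oxy]heptanal | CC(=O)CC[C@@](O[Si](CC)(CC)CC)(C(C)C)CC=O | intermediate (not isolated)
4 | (5R)-2-methyl-5-(propan-2-yl)-5-[(triethylsilyl)oxy]cyclopent-1-ene-1-carbaldehyde | CC1=C(C=O)[C@](O[Si](CC)(CC)CC)(C(C)C)CC1 | intermediate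
5 | triethyl{[(E)-{(2R)-5-methylidene-2-(propan-2-yl)-2-[(triethylsilyl)oxy]cyclopentylidene}methyl]oxy}silane | C=C1CC[C@@](O[Si](CC)(CC)CC)(C(C)C)/C1=C/O[Si](CC)(CC)CC | intermediate
6 | sodium benzenesulfinate | [Na+].[O-]S(=O)c1ccccc1 | starting material
7 | 3-chloro-2-methylprop-1-ene | CC(=C)CCl | starting material
8 | [(2-methylprop-2-en-1-yl)sulfonyl]benzene | CC(=C)CS(=O)(=O)c1ccccc1 | intermediate
9 | [(1-diazo-2-methylprop-2-en-1-yl)sulfonyl]benzene | CC(=C)C(=[N+]=[N-])S(=O)(=O)c1ccccc1 | intermediate
10 | (5R)-1-(phenylsulfonyl)-1-(prop-1-en-2-yl)-5-(propan-2-yl)-5-[(triethylsilyl)oxy]-4-{(E)-[(triethylsilyl)oxy]methylidene}spiro[2.4]heptane (cyclopropane centres undefined) | CC(=C)C1(CC12CC[C@@](O[Si](CC)(CC)CC)(C(C)C)/C2=C/O[Si](CC)(CC)CC)S(=O)(=O)c1ccccc1 | intermediate (not isolated)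
11 | (3R)-6-methyl-7-(phenylsulfonyl)-3-(propan-2-yl)-3,4-bis[(triethylsilyl)oxy]-1,2,3,4,5,8-hexahydroazulene (C4 epimers) | CC1=C(S(=O)(=O)c2ccccc2)CC2=C(C(O[Si](CC)(CC)CC)C1)[C@](O[Si](CC)(CC)CC)(C(C)C)CC2 | intermediate (not isolated)
12 | (3R)-6-methyl-7-(phenylsulfonyl)-3-(propan-2-yl)-1,2,3,4,5,8-hexahydroazulene-3,4-diol (C4 epimers) | CC1=C(S(=O)(=O)c2ccccc2)CC2=C(C(O)C1)[C@](O)(C(C)C)CC2 | intermediate
13 | (3R)-6-methyl-3-(propan-2-yl)-1,2,3,4,5,8-hexahydroazulene-3,4-diol (C4 epimers) | CC1=CCC2=C(C(O)C1)[C@](O)(C(C)C)CC2 | intermediate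
14 | (3R)-3-hydroxy-6-methyl-3-(propan-2-yl)-2,3,5,8-tetrahydroazulen-4(1H)-one | CC1=CCC2=C(C(=O)C1)[C@](O)(C(C)C)CC2 | intermediate
15 | dilithium salt (C3 alkoxide, C3a=C4 enolate) of the methyl adduct, (3R,8aR) | CC1=CC[C@@]2(C)CC[C@@](O[Li])(C(C)C)C2=C(O[Li])C1 | intermediate (not isolated)
16 | (3R,3aR,8aR)-3-hydroxy-6,8a-dimethyl-3-(propan-2-yl)-2,3,3a,5,8,8a-hexahydroazulen-4(1H)-one | CC1=CC[C@@]2(C)CC[C@@](O)(C(C)C)[C@@H]2C(=O)C1 | intermediate
17 | (3R,3aS,4S,8aR)-6,8a-dimethyl-3-(propan-2-yl)-1,2,3,3a,4,5,8,8a-octahydroazulene-3,4-diol | CC1=CC[C@@]2(C)CC[C@@](O)(C(C)C)[C@@H]2[C@@H](O)C1 | intermediate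
18 | 2-acetoxybenzoyl chloride | CC(=O)Oc1ccccc1C(Cl)=O | starting material
19 | (3R,3aS,4S,8aR)-3-hydroxy-6,8a-dimethyl-3-(propan-2-yl)-1,2,3,3a,4,5,8,8a-octahydroazulen-4-yl 2-(acetyloxy)benzoate | CC1=CC[C@@]2(C)CC[C@@](O)(C(C)C)[C@@H]2[C@@H](OC(=O)c2ccccc2OC(C)=O)C1 | intermediate (not isolated)
20 | (3R,3aS,4S,8aR)-3-hydroxy-6,8a-dimethyl-3-(propan-2-yl)-1,2,3,3a,4,5,8,8a-octahydroazulen-4-yl 2-hydroxybenzoate | CC1=CC[C@@]2(C)CC[C@@](O)(C(C)C)[C@@H]2[C@@H](OC(=O)c2ccccc2O)C1 | target

Total step count: 11. Longest linear sequence: 9 steps (1, 2, 3, 6, 7, 8, 9, 10, 11); steps 4 and 5 form the side branch.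

Steps most likely to fail

Step 6. The dienol ether may attack the vinylogous terminus of the sulfonyl carbenoid instead of the carbene carbon, 9 may cyclize to a pyrazole before it reaches the catalyst, or the sequence may stall at the cyclopropane because the inward-pointing silyloxy group slows the rearrangement (with ring closure to a cyclopentene as an escape). The fallback uses the best-precedented donor/acceptor partner and removes its extra carbon by decarbonylation. It sets out from 5: the same dirhodium catalysis with methyl 2-diazo-3-methylbut-3-enoate F1 (Regitz diazo transfer to commercial methyl 3-methylbut-3-enoate) would give the bis-silyl ester cycloadduct F2 and, after HF·pyridine, the diol ester F3. Reduction with i-Bu2AlH would give the triol F4, MnO2 would oxidize both allylic alcohols to the keto enal F5, and Tsuji–Wilkinson decarbonylation with stoichiometric RhCl(PPh3)3 in hot toluene would remove the formyl carbon. The fallback comes back to the route at enone 14.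

Step 9. Addition to the tetrasubstituted enone may be too slow and lose to enolization at the doubly activated C5 methylene, and protonation of the enolate may not give the trans ring fusion. The fallback replaces the cuprate by a small ylide and a reductive ring opening. It sets out from 14: Corey–Chaykovsky cyclopropanation with dimethylsulfoxonium methylide (Me3S(O)I, NaH, DMSO) would add the methylene anti to the isopropyl group to give the cyclopropyl ketone F6. SmI2 (THF/DMPU, t-BuOH) would then cleave the exocyclic cyclopropane bond that overlaps with the ketyl, leaving the angular methyl group on C8a and a samarium enolate whose protonation is governed by the same thermodynamic preference. The fallback comes back at 16.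

Step 10. Intermolecular hydride attack from the open face, away from the angular methyl group, may outrun internal delivery and give the axial C4 epimer. The fallback accepts that selectivity and inverts the centre while forming the ester. It sets out from 16: NaBH4 (MeOH, −20 °C) would give the 4-epi-diol F7, and Mitsunobu esterification with salicylic acid (PPh3, diisopropyl azodicarboxylate, toluene) would install the salicylate with inversion at C4. The fallback arrives directly at 20.

Further compounds
F1 | step 6 | methyl 2-diazo-3-methylbut-3-enoate | COC(=O)C(=[N+]=[N-])C(C)=C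
F2 | step 6 | methyl (3R)-6-methyl-3-(propan-2-yl)-3,4-bis[(triethylsilyl)oxy]-1,2,3,4,5,8-hexahydroazulene-7-carboxylate (C4 epimers; locants as in 12) | CC1=C(C(=O)OC)CC2=C(C(O[Si](CC)(CC)CC)C1)[C@](O[Si](CC)(CC)CC)(C(C)C)CC2
F3 | step 6 | methyl (3R)-3,4-dihydroxy-6-methyl-3-(propan-2-yl)-1,2,3,4,5,8-hexahydroazulene-7-carboxylate (C4 epimers; locants as in 12) | CC1=C(C(=O)OC)CC2=C(C(O)C1)[C@](O)(C(C)C)CC2
F4 | step 6 | (3R)-7-(hydroxymethyl)-6-methyl-3-(propan-2-yl)-1,2,3,4,5,8-hexahydroazulene-3,4-diol (C4 epimers) | CC1=C(CO)CC2=C(C(O)C1)[C@](O)(C(C)C)CC2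
F5 | step 6 | (3R)-3-hydroxy-6-methyl-4-oxo-3-(propan-2-yl)-1,2,3,4,5,8-hexahydroazulene-7-carbaldehyde (locants as in 12) | CC1=C(C=O)CC2=C(C(=O)C1)[C@](O)(C(C)C)CC2
F6 | step 9 | (3R)-3-hydroxy-6-methyl-3-(propan-2-yl)-2,3,5,8-tetrahydro-1H-3a,8a-methanoazulen-4-one, methano bridge cis to the C3 hydroxyl | CC1=CC[C@]23C[C@@]2(C(=O)C1)[C@](O)(C(C)C)CC3
F7 | step 10 | (3R,3aS,4R,8aR)-6,8a-dimethyl-3-(propan-2-yl)-1,2,3,3a,4,5,8,8a-octahydroazulene-3,4-diol | CC1=CC[C@@]2(C)CC[C@@](O)(C(C)C)[C@@H]2[C@H](O)C1
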